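Count the chains.

common to all: Z 20 mM; Q 0.20 mM
- west: X 1 mM; run made earlier
- south: X 1.7 mM; run made earlier
- north-west: X 2.2 mM; run made earlier
- birch: X 2.00 mM; time 1.0 h
- larch: X 1.20 mM; time 1.0 h

| run | time / min | J / % | Z / % |
|---|---|---|---|
| west | 12.0 | 1.7 | 100.5 |
| west | 25.0 | 7.6 | 89.9 |
| west | 40.0 | 17.0 | 82.9 |
| west | 50.0 | 26.0 | 75.4 |
| west | 60.0 | 33.0 | 68.0 |
| south | 12.0 | 3.5 | 98.5 |
| south | 25.0 | 7.1 | 94.4 |
| south | 40.0 | 16.5 | 83.2 |
| south | 50.0 | 24.1 | 76.7 |
| south | 60.0 | 31.2 | 66.5 |
| north-west | 5.00 | 1.4 | 99.4 |
| north-west | 15.0 | 4.0 | 95.3 |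
| north-west | 30.0 | 10.3 | 90.3 |
| north-west | 40.0 | 17.7 | 82.2 |
| north-west | 60.0 | 30.9 | 66.6 |

(scatter of a reading: 1 percentage point)

- the average divides the monomer in chains by the number of chains begun, living and dead together
- the earlier runs do not show the number of chains; that part of a forecast is a guess

- which of the two ends with the longer chains by the average number of monomer units in a chain (chains begun, living or dead) ("neither" if they lie within 10%) (birch / larch / neither)
- average number of monomer units in a chain (chains begun, living or dead) at the end, birch
- average number of monomer units in a chain (chains begun, living or dead) at the end, larch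

The length asked for is J divided by the chains begun, so we reckon J first. At 60.0 min the earlier runs read 33.0%, 31.2% and 30.9% as X goes from 1 mM to 2.2 mM, a spread of 2.1 percentage points against a scatter of 1 point. So we take their mean, 31.7%, for birch and for larch at 1.0 h. The readings do not show the chains, so we guess that they start from Q and not from X. If every Q charged had begun a chain, the length would be 31.7.

That is the weak link, since Q may not be spent by then. From the mean J at 25.0 min, 40.0 min and 60.0 min, the pace per Z left (the pseudo-first-order coefficient of each interval) reads 0.00739 min⁻¹ and then 0.00971 min⁻¹, a factor of 1.31. Chains arriving steadily would give 1.54, so the factor read is smaller, which hints, within the scatter of 1 point, at a supply that is slowing. Trying a half-life of 30.0 min for Q gives 1.30, which fits this loose reading. The share of Q spent by 1.0 h, the spent share, is then 75.0%. Dividing by it gives a length of 42.3 in both flasks, so we commit to no difference.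

The forecast said larch, with 5 for birch and 8 for larch, on the ground that “Chains then follow X consumed”, which differs from our reckoning.

    Z + G → J + G, rate k1*[G]*[Z] (k = 80.0 L mol⁻¹ min⁻¹)
    G + X → D (k = 1.10 L mol⁻¹ min⁻¹)
    Q → L (k = 0.0210 min⁻¹)
    Z + L → G + J (k = 25.0 L mol⁻¹ min⁻¹)

The flasks give 45.2 for birch and 45.9 for larch, so the answer is neither, beside our 42.3. In birch at 1.00 h, X stands at 99.5% of its charge and Q at 28.4%, where our spent share leaves 25.0%. The neighbour of larch charged with 0.80 mM of Q holds 78.1% J at the end, so the spent share reckons its length at 26.0, and that flask stands at 29.2.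

(The numbers in the tables stem from a simulated flask with made-up constants, noise included.)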